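All runs come from a simulation for substances that don't exist, and the scatter is random.

Take over this bench.

in all of them: gas 22 mM (held)

| run | starting material | remark | time |
|---|---|---|---|
| green | 0.050 M | run made earlier |  |
| blue | 0.074 M | run made earlier |  |
| Monday's | 0.099 M |  | 12 h |
| Friday's | 0.099 M |  | 15 h |
| Thursday's | 0.099 M |  | 20 h |

| run | time / h | starting material / % | isomer of the product / % | target / % | tight pair / % |
|---|---|---|---|---|---|
| green | 1.00 | 79.2 | 2.8 | 18.2 | 0.5 |
| green | 3.00 | 48.9 | 8.2 | 43.6 | 0 |
| green | 5.00 | 29.5 | 11.4 | 60.0 | 0 |
| green | 8.00 | 14.5 | 12.6 | 73.5 | 0.3 |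
| green | 12.0 | 4.9 | 14.1 | 80.2 | 0.7 |
| green | 15.0 | 2.3 | 14.6 | 82.9 | 0 |
| blue | 1.00 | 79.4 | 3.2 | 17.8 | 0 |
| blue | 3.00 | 48.0 | 8.4 | 44.1 | 0 |
| blue | 5.00 | 30.2 | 10.3 | 60.9 | 0.1 |
| blue | 8.00 | 14.3 | 14.0 | 73.7 | 0 |
| blue | 12.0 | 6.2 | 14.5 | 81.3 | 0 |
| blue | 15.0 | 1.8 | 13.6 | 83.1 | 0 |

(each reading ± 0.5 percentage points)

- which of these there is most of at the end, counted by the starting material in it, Monday's (tight pair / target / isomer of the product / starting material)
- which of these there is most of at the end, counted by the starting material in it, Friday's (tight pair / target / isomer of the product / starting material)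
- which of these there is most of at the end, counted by the starting material in it, Thursday's (tight pair / target / isomer of the product / starting material)
- the largest of these amounts at the end, in percent of the starting material charged, Monday's
- the largest of these amounts at the end, in percent of the starting material charged, Friday's
- the largest of these amounts at the end, in percent of the starting material charged, Thursday's

- at the start none of reagent is dissolved
- steps under discussion: starting material <-> tight pair; tight pair <-> loose pair; reagent + tight pair -> target; reagent + loose pair -> isomer of the product; gas <-> reagent

In Monday's, Friday's and Thursday's flasks, starting material is turning into target and its isomer under held gas. I carry a single reckoning, and I start from the green run's readings at 3.00 h and 8.00 h: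

k = ln(48.9% / 14.5%) / (8.00 h − 3.00 h) = 0.243 /h

This is the clock of the starting material, the fall per hour in the logarithm of the fraction left. The blue run gives 0.242 /h, so both charges look pseudo-first-order. The green run's last readings give target a share of what has reacted, its selectivity:

share = 82.9% / (82.9% + 14.6%) = 85.0%

Left is exp(−k·t), and target is the share of what is not left. I go round once more on the green reading at 12.0 h, which I have not used. The reckoning gives 80.4% of target, and the reading is 80.2%. So I commit, assuming that the clock holds at 0.099 M:

Monday's: left 5.41%, target 80.4%
Friday's: left 2.61%, target 82.8%
Thursday's: left 0.773%, target 84.3%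

By this reckoning target is the largest amount in each flask. Leave the gas held at 22 mM, the level at which the clock was read.

The forecast, with figures of its own, names target in each flask at 80.2%, 82.6% and 84.1%, on the ground that “capture by the reagent is fast”.

The flasks give target each time, at 80.5%, 82.9% and 84.4%, with 5.32%, 2.54% and 0.743% of starting material left.

    starting material ⇌ tight pair (K = 0.00121, k = 0.754 /h)
    tight pair ⇌ loose pair (K = 0.390, k = 391 /h)
    reagent + tight pair → target (k = 11700 /M/h)
    reagent + loose pair → isomer of the product (k = 5940 /M/h)
    gas ⇌ reagent, rate k5*(csat - [reagent]) (kL = 39.9 /h)

So my clock and share carry over to the larger charge. Target leads in Monday's flask because the loose pair runs back to the tight pair. With that backward step taken away, the same run falls from 80.5% to 38.5% of target, and the answer turns.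

On the neighbour, Monday's flask read at 8.0 h, the clock leaves 14.3% and gives 72.8% of target. The computed flask holds 14.2% of starting material and 72.9% of target.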